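**Retrosynthetic overview**

- Isogemichalcone B ⇐ removal of four MOM ethers ⇐ allylic ester of a side-chain primary alcohol with MOM-protected p-coumaric acid ⇐ desilylation of a silyl-protected tris-MOM chalcone.
- Feature and key cut: the chalcone carbonyl carbon lies between C1 of ring A and Cα of the styryl unit. Both of its C–C bonds are cut and the carbon is supplied as carbon monoxide, leaving a ring A aryl iodide and an (E)-styrylboronate (carbonylative Suzuki–Miyaura coupling).
- Ring A iodide ⇐ resorcinol bis-MOM ether by two directed metalations: allylation at C2 with an (E)-4-silyloxy prenyl-type bromide (from prenyl acetate by E-selective allylic oxidation), then iodination at C4.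
- Styrylboronate and protected coumaric acid ⇐ one aldehyde, 4-(methoxymethoxy)benzaldehyde (boron–Wittig olefination; Knoevenagel–Doebner condensation).
- No ring is formed: both benzene rings are bought (resorcinol, 4-hydroxybenzaldehyde). The three E alkenes come from the Riley oxidation, the boron–Wittig step and the Doebner step.

Key step: step 11

Remark: ring A is the resorcinol-derived ring that carries the ketone; the pinacol boronate is assumed to transmetalate to the aroylpalladium intermediate under carbonate with a few equivalents of water.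

**Route**

Step 1
Reactants: 1 prenyl acetate (3-methylbut-2-en-1-yl acetate)
Product: 2 (E)-4-hydroxy-3-methylbut-2-en-1-yl acetate
Conditions: SeO2 (0.2 equiv), t-BuOOH (2 equiv), salicylic acid (0.1 equiv), CH2Cl2, rt, stopped before over-oxidation to the enal becomes significant
Reagents that add atoms: tert-butyl hydroperoxide, CC(C)(C)OO
Why: Riley allylic oxidation (ene reaction, then [2,3]-sigmatropic shift of the allylseleninic acid) hydroxylates the methyl group trans to the acetoxymethyl substituent of a trisubstituted alkene, so the (E)-allylic alcohol should form.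

Step 2
Reactants: 2 (E)-4-hydroxy-3-methylbut-2-en-1-yl acetate
Product: 3 (E)-4-(tert-butyldimethylsilyloxy)-3-methylbut-2-en-1-yl acetate
Conditions: TBSCl, imidazole, DMF, 0 °C to rt
Reagents that add atoms: tert-butyldimethylsilyl chloride, CC(C)(C)[Si](C)(C)Cl
Why: Imidazole-promoted silylation of a primary alcohol (Corey silyl ether formation) leaves the acetate and the alkene untouched.

Step 3
Reactants: 3 (E)-4-(tert-butyldimethylsilyloxy)-3-methylbut-2-en-1-yl acetate
Product: 4 (E)-4-(tert-butyldimethylsilyloxy)-3-methylbut-2-en-1-ol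
Conditions: K2CO3 (0.2 equiv), MeOH, 0 °C to rt
Reagents that add atoms: none
Why: Base-catalysed transesterification (methanolysis) removes the acetate, while a primary alkyl TBS ether is stable to carbonate in methanol.

Step 4
Reactants: 4 (E)-4-(tert-butyldimethylsilyloxy)-3-methylbut-2-en-1-ol
Product: 5 {[(E)-4-bromo-2-methylbut-2-en-1-yl]oxy}(tert-butyl)dimethylsilane
Conditions: CBr4, PPh3, CH2Cl2, 0 °C
Reagents that add atoms: carbon tetrabromide, BrC(Br)(Br)Br
Why: Appel bromination displaces the primary allylic oxyphosphonium by bromide under neutral conditions, which keeps the silyl ether and the E geometry.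

Step 5
Reactants: 6 resorcinol
Product: 7 1,3-bis(methoxymethoxy)benzene
Conditions: NaH (2.4 equiv), MOMCl (2.4 equiv), DMF, 0 °C to rt
Reagents that add atoms: chloromethyl methyl ether, COCCl
Why: Williamson-type O-alkylation of the bis-phenoxide with the reactive chloromethyl ether should give the bis-MOM ether cleanly.

Step 6
Reactants: 7 1,3-bis(methoxymethoxy)benzene; 5 {[(E)-4-bromo-2-methylbut-2-en-1-yl]oxy}(tert-butyl)dimethylsilane
Product: 9 tert-butyl{[(E)-4-[2,6-bis(methoxymethoxy)phenyl]-2-methylbut-2-en-1-yl]oxy}dimethylsilane, via 2-lithio-1,3-bis(methoxymethoxy)benzene 8 (not isolated)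
Conditions: n-BuLi, THF, 0 °C to rt; CuI (copper monoiodide, 10 mol %), then 5, −78 °C to rt
Reagents that add atoms: none
Why: Directed ortho-metalation occurs at C2 between the two MOM ethers, and copper-catalysed SN2 allylation at the unhindered primary carbon of the bromide keeps the E alkene.

Step 7
Reactants: 9 tert-butyl{[(E)-4-[2,6-bis(methoxymethoxy)phenyl]-2-methylbut-2-en-1-yl]oxy}dimethylsilane
Product: 11 tert-butyl{[(E)-4-[3-iodo-2,6-bis(methoxymethoxy)phenyl]-2-methylbut-2-en-1-yl]oxy}dimethylsilane, via ring-lithiated aryllithium 10 (not isolated)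
Conditions: n-BuLi, TMEDA, Et2O, 0 °C; I2 in THF, −78 °C to rt
Reagents that add atoms: iodine, II
Why: A second directed ortho-metalation, steered by coordination of the butyllithium–TMEDA complex to a MOM ether in a weakly coordinating solvent, should lithiate the ring carbon next to that ether (the two free ortho sites are equivalent), and iodine traps the aryllithium.

Step 8
Reactants: 12 4-hydroxybenzaldehyde
Product: 13 4-(methoxymethoxy)benzaldehyde
Conditions: NaH (1.2 equiv), MOMCl (1.2 equiv), DMF, 0 °C to rt
Reagents that add atoms: chloromethyl methyl ether, COCCl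
Why: Williamson-type O-alkylation of the phenoxide gives the MOM ether and leaves the aldehyde unchanged.

Step 9
Reactants: 13 4-(methoxymethoxy)benzaldehyde
Product: 14 (E)-2-{2-[4-(methoxymethoxy)phenyl]vinyl}-4,4,5,5-tetramethyl-1,3,2-dioxaborolane
Conditions: lithium 2,2,6,6-tetramethylpiperidide (from the amine and n-BuLi), CH2(Bpin)2, THF, 0 °C; then 13, −78 °C to rt; H2O work-up
Reagents that add atoms: bis(4,4,5,5-tetramethyl-1,3,2-dioxaborolan-2-yl)methane, CC1(C)OB(CB2OC(C)(C)C(C)(C)O2)OC1(C)C
Why: Boron–Wittig olefination, in which the lithiated geminal bis(boronate) adds to the aldehyde and syn-elimination of the boron–oxygen unit follows, should give the trans-alkenylboronate.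

Step 10
Reactants: 13 4-(methoxymethoxy)benzaldehyde
Product: 16 (E)-3-[4-(methoxymethoxy)phenyl]acrylic acid, via 4-(methoxymethoxy)benzylidenemalonic acid 15 (not isolated)
Conditions: malonic acid (2 equiv), pyridine, piperidine (cat.), 90 °C; cold dilute citric acid work-up
Reagents that add atoms: malonic acid, O=C(O)CC(=O)O
Why: Knoevenagel–Doebner condensation followed by decarboxylation in pyridine gives the (E)-cinnamic acid, and the MOM ether is stable in the basic medium.

Step 11
Reactants: 11 tert-butyl{[(E)-4-[3-iodo-2,6-bis(methoxymethoxy)phenyl]-2-methylbut-2-en-1-yl]oxy}dimethylsilane; 17 carbon monoxide; 14 (E)-2-{2-[4-(methoxymethoxy)phenyl]vinyl}-4,4,5,5-tetramethyl-1,3,2-dioxaborolane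
Product: 18 (E)-1-{3-[(E)-4-(tert-butyldimethylsilyloxy)-3-methylbut-2-en-1-yl]-2,4-bis(methoxymethoxy)phenyl}-3-[4-(methoxymethoxy)phenyl]prop-2-en-1-one
Conditions: PdCl2(PPh3)2 (5 mol %), K2CO3 (3 equiv), H2O (5 equiv), CO (5 bar), anisole, 80 °C
Reagents that add atoms: none
Why: Carbonylative Suzuki–Miyaura coupling: zerovalent palladium, formed from PdCl2(PPh3)2, inserts into the C–I bond of 11, CO inserts into the aryl–palladium bond to give an aroylpalladium iodide, the carbonate-activated alkenylboronate 14 transmetalates with retention of geometry, and reductive elimination forms the C(=O)–Cα bond. The closest known reaction type is the three-component coupling of aryl iodides, carbon monoxide and organoboron reagents to give diaryl ketones and enones. No ring is closed and no stereocentre is created; the (E)-enone geometry is inherited from the boronate. The selectivity needed is carbonylative over direct coupling: the electron-rich iodide with an ortho MOM ether gives an arylpalladium species that transmetalates slowly, so capture of CO at a few bar in anisole should win. The allylic silyl ether is not ionised by zerovalent palladium, and the MOM ethers are inert to carbonate.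

Step 12
Reactants: 18 (E)-1-{3-[(E)-4-(tert-butyldimethylsilyloxy)-3-methylbut-2-en-1-yl]-2,4-bis(methoxymethoxy)phenyl}-3-[4-(methoxymethoxy)phenyl]prop-2-en-1-one
Product: 19 (E)-1-{3-[(E)-4-hydroxy-3-methylbut-2-en-1-yl]-2,4-bis(methoxymethoxy)phenyl}-3-[4-(methoxymethoxy)phenyl]prop-2-en-1-one
Conditions: Bu4NF, AcOH (1:1), THF, 0 °C to rt
Reagents that add atoms: none
Why: Fluoride-mediated desilylation, buffered with acetic acid, cleaves only the Si–O bond and leaves the MOM ethers and the enone alone.

Step 13
Reactants: 19 (E)-1-{3-[(E)-4-hydroxy-3-methylbut-2-en-1-yl]-2,4-bis(methoxymethoxy)phenyl}-3-[4-(methoxymethoxy)phenyl]prop-2-en-1-one; 16 (E)-3-[4-(methoxymethoxy)phenyl]acrylic acid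
Product: 20 (E)-4-{2,6-bis(methoxymethoxy)-3-[(E)-3-[4-(methoxymethoxy)phenyl]acryloyl]phenyl}-2-methylbut-2-en-1-yl (E)-3-[4-(methoxymethoxy)phenyl]acrylate
Conditions: DCC, DMAP (cat.), CH2Cl2, 0 °C to rt
Reagents that add atoms: none
Why: Steglich esterification, with DMAP relaying the acyl group from the O-acylisourea, acylates the unhindered primary allylic alcohol without touching either alkene.

Step 14
Reactants: 20 (E)-4-{2,6-bis(methoxymethoxy)-3-[(E)-3-[4-(methoxymethoxy)phenyl]acryloyl]phenyl}-2-methylbut-2-en-1-yl (E)-3-[4-(methoxymethoxy)phenyl]acrylate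
Product: 21 isogemichalcone B, (E)-4-{2,6-dihydroxy-3-[(E)-3-(4-hydroxyphenyl)acryloyl]phenyl}-2-methylbut-2-en-1-yl (E)-3-(4-hydroxyphenyl)acrylate
Conditions: 3 M aq HCl, MeOH, rt to 40 °C, quenched with NaHCO3 as soon as the last MOM ether is gone
Reagents that add atoms: none
Why: Acid-catalysed transacetalisation to methanol removes all four aryl MOM ethers under conditions mild enough that the allylic ester and the 2'-hydroxychalcone should survive.

**Compound list**

1 | prenyl acetate (3-methylbut-2-en-1-yl acetate) | CC(C)=CCOC(C)=O | starting material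
2 | (E)-4-hydroxy-3-methylbut-2-en-1-yl acetate | C/C(=C\COC(C)=O)CO | intermediate
3 | (E)-4-(tert-butyldimethylsilyloxy)-3-methylbut-2-en-1-yl acetate | C/C(=C\COC(C)=O)CO[Si](C)(C)C(C)(C)C | intermediate
4 | (E)-4-(tert-butyldimethylsilyloxy)-3-methylbut-2-en-1-ol | C/C(=C\CO)CO[Si](C)(C)C(C)(C)C | intermediate
5 | {[(E)-4-bromo-2-methylbut-2-en-1-yl]oxy}(tert-butyl)dimethylsilane | C/C(=C\CBr)CO[Si](C)(C)C(C)(C)C | intermediate
6 | resorcinol | Oc1cccc(O)c1 | starting material
7 | 1,3-bis(methoxymethoxy)benzene | COCOc1cccc(OCOC)c1 | intermediate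
8 | 2-lithio-1,3-bis(methoxymethoxy)benzene | [Li]c1c(OCOC)cccc1OCOC | intermediate
9 | tert-butyl{[(E)-4-[2,6-bis(methoxymethoxy)phenyl]-2-methylbut-2-en-1-yl]oxy}dimethylsilane | C/C(=C\Cc1c(OCOC)cccc1OCOC)CO[Si](C)(C)C(C)(C)C | intermediate
10 | tert-butyl{[(E)-4-[3-lithio-2,6-bis(methoxymethoxy)phenyl]-2-methylbut-2-en-1-yl]oxy}dimethylsilane | C/C(=C\Cc1c(OCOC)ccc([Li])c1OCOC)CO[Si](C)(C)C(C)(C)C | intermediate
11 | tert-butyl{[(E)-4-[3-iodo-2,6-bis(methoxymethoxy)phenyl]-2-methylbut-2-en-1-yl]oxy}dimethylsilane | C/C(=C\Cc1c(OCOC)ccc(I)c1OCOC)CO[Si](C)(C)C(C)(C)C | intermediate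
12 | 4-hydroxybenzaldehyde | O=Cc1ccc(O)cc1 | starting material
13 | 4-(methoxymethoxy)benzaldehyde | COCOc1ccc(C=O)cc1 | intermediate
14 | (E)-2-{2-[4-(methoxymethoxy)phenyl]vinyl}-4,4,5,5-tetramethyl-1,3,2-dioxaborolane | COCOc1ccc(/C=C/B2OC(C)(C)C(C)(C)O2)cc1 | intermediate
15 | 4-(methoxymethoxy)benzylidenemalonic acid | COCOc1ccc(C=C(C(=O)O)C(=O)O)cc1 | intermediate
16 | (E)-3-[4-(methoxymethoxy)phenyl]acrylic acid | COCOc1ccc(/C=C/C(=O)O)cc1 | intermediate
17 | carbon monoxide | [C-]#[O+] | starting material
18 | (E)-1-{3-[(E)-4-(tert-butyldimethylsilyloxy)-3-methylbut-2-en-1-yl]-2,4-bis(methoxymethoxy)phenyl}-3-[4-(methoxymethoxy)phenyl]prop-2-en-1-one | C/C(=C\Cc1c(OCOC)ccc(C(=O)/C=C/c2ccc(OCOC)cc2)c1OCOC)CO[Si](C)(C)C(C)(C)C | intermediate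
19 | (E)-1-{3-[(E)-4-hydroxy-3-methylbut-2-en-1-yl]-2,4-bis(methoxymethoxy)phenyl}-3-[4-(methoxymethoxy)phenyl]prop-2-en-1-one | C/C(=C\Cc1c(OCOC)ccc(C(=O)/C=C/c2ccc(OCOC)cc2)c1OCOC)CO | intermediate
20 | (E)-4-{2,6-bis(methoxymethoxy)-3-[(E)-3-[4-(methoxymethoxy)phenyl]acryloyl]phenyl}-2-methylbut-2-en-1-yl (E)-3-[4-(methoxymethoxy)phenyl]acrylate | C/C(=C\Cc1c(OCOC)ccc(C(=O)/C=C/c2ccc(OCOC)cc2)c1OCOC)COC(=O)/C=C/c1ccc(OCOC)cc1 | intermediate
21 | isogemichalcone B | C/C(=C\Cc1c(O)ccc(C(=O)/C=C/c2ccc(O)cc2)c1O)COC(=O)/C=C/c1ccc(O)cc1 | target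

**Step count**

Total steps: 14. Longest linear sequence: 10 steps (steps 1, 2, 3, 4, 6, 7, 11, 12, 13, 14, from prenyl acetate).

**Steps most likely to fail**

1. Step 11 (carbonylative coupling). Transmetalation may overtake CO insertion and give the non-carbonylated stilbene. The alkenylboronate may also protodeboronate, or the aroylpalladium intermediate may be captured by water when the pinacol ester transmetalates slowly. The fallback sets out from iodide 11 and acid 16 and abandons the palladium step for an acyl-transfer route. Acid 16 is converted with carbonyldiimidazole and N,O-dimethylhydroxylamine hydrochloride in CH2Cl2 into (E)-N-methoxy-N-methyl-3-[4-(methoxymethoxy)phenyl]acrylamide F1. Iodide 11 undergoes iodine–lithium exchange (t-BuLi, 2 equiv, THF, −78 °C) to regenerate aryllithium 10. This adds 1,2 to F1, and the chelated tetrahedral adduct collapses on work-up to the enone. The fallback returns to the route at 18.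

2. Step 7 (directed lithiation–iodination). The base may deprotonate the doubly activated benzylic–allylic methylene, which is flanked by two coordinating MOM ethers, or the position alpha to the silyl ether, instead of the ring C–H. The fallback sets out from 9 and replaces metalation by electrophilic aromatic substitution: N-iodosuccinimide (1.0 equiv) in MeCN or DMF at 0 °C. The target carbon is ortho to one ether and para to the other, and the ring is more nucleophilic than the trisubstituted alkene. The fallback returns to the route at 11 and makes no new compound (F0).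

3. Step 14 (global MOM removal). The acid may cause methanolysis of the allylic coumarate, cyclisation of the freed 2'-hydroxychalcone to the flavanone, or addition of an ortho phenol to the side-chain alkene. The fallback sets out from alcohol 19 and reverses the order of deprotection and esterification. The three MOM ethers are removed first (HCl, MeOH, rt), when no ester is present, to give (E)-1-{2,4-dihydroxy-3-[(E)-4-hydroxy-3-methylbut-2-en-1-yl]phenyl}-3-(4-hydroxyphenyl)prop-2-en-1-one F2. The primary allylic alcohol of F2 is then esterified with commercial, unprotected p-coumaric acid under Mitsunobu conditions (PPh3, diisopropyl azodicarboxylate, THF, 0 °C). The carboxylic acid is far more acidic than the phenols and should act as the pronucleophile. The fallback returns to the route at 21.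

**Further compounds**

F1 | step 11 | (E)-N-methoxy-N-methyl-3-[4-(methoxymethoxy)phenyl]acrylamide | COCOc1ccc(/C=C/C(=O)N(C)OC)cc1
F0 | step 7 | none | none
F2 | step 14 | (E)-1-{2,4-dihydroxy-3-[(E)-4-hydroxy-3-methylbut-2-en-1-yl]phenyl}-3-(4-hydroxyphenyl)prop-2-en-1-one | C/C(=C\Cc1c(O)ccc(C(=O)/C=C/c2ccc(O)cc2)c1O)CO
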